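## The problem

The target is a flavonol: benzene ring A is fused through C4a–C8a to the 4-pyranone ring C, which carries a hydroxyl at C3 and the 4-prenyloxyphenyl ring B at C2. It has no stereocentre, so the difficulty lies in regiochemistry and functional-group tolerance, not in stereocontrol. Ring A carries oxygen on four neighbouring carbons (O1 on C8a, OMe on C8, OH on C7 and on C5), and only one of these oxygens is methylated. The methoxy group must end up at C8 and not at C6, and because 5-oxygenated flavones can ring-open and reclose to the 6-isomer under acid or strong base, its position is best fixed before ring C exists. The prenyl aryl ether is the fragile group: acids cleave it, peracids and dioxiranes epoxidise its trisubstituted alkene, and hydrogenation saturates it. This excludes benzyl or acetal protection of the 5- and 7-hydroxyls at the end of the route and excludes epoxidation as the way to the 3-hydroxyl. The feature that opens the structure is C3: a single carbon between C4, a carboxyl-level carbon attached to ring A, and C2, a carboxyl-level carbon attached to ring B that is already bonded to O1. An O-aroylsalicylic acid therefore holds every skeletal atom except C3, and a one-carbon reagent that makes one single bond and one double bond completes ring C.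

## Retrosynthesis

**Target 24 to diallyl ether 23.** The two O–allyl bonds at C5 and C7 are cut last. Allyl is chosen over benzyl (hydrogenolysis would reduce the prenyl alkene) and over acetals (acid endangers the prenyl ether). Zerovalent palladium ionises an unsubstituted allyl aryl ether much faster than the hindered prenyl ether, and the forward step must keep that distinction.

**Flavonol 23 to flavone 20.** The C3–O bond is cut. C3–H is the only vinylic C–H beside the carbonyl, so deprotonation, borylation and oxidation place the oxygen without ambiguity. Epoxidation of the C2=C3 bond would be the usual alternative, but the prenyl alkene would react first. The forward step asks that the amide base metalates C3 at −78 °C faster than it touches the allylic O–CH2 groups, and that the peroxide spares the prenyl alkene.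

**Flavone 20 to acid chloride 15 and ylide 17.** C3–C4 and C2=C3 are cut, which removes ring C and leaves C3 as methylenetriphenylphosphorane 17, made from the salt 16. The neighbouring cut, the diketone cyclodehydration at O1–C2, needs an o-hydroxyacetophenone and acid that the prenyl ether may not survive; chalcone routes need oxidants. Here both flanks of C3 are simple carboxylic acid derivatives and O1–C2 already exists as an ester. Which phenol carries the aroyl group decides between the 8- and 6-methoxy series, before any ring closure. The forward reaction must acylate the ylide at the acid chloride only and then olefinate an ester carbonyl, which intramolecularity makes feasible.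

**Acid chloride 15 to acid 14, aldehyde ester 13, salicylaldehyde 8 and acid 12.** The C–Cl bond, the carboxyl oxidation level and the ester C–O bond are undone in turn. The phenol is acylated at the aldehyde stage because a free salicylic acid would give mixed anhydrides. The aldehyde is then oxidised with chlorite, which leaves ester, allyl and prenyl groups alone if hypochlorite is scavenged. Compound 8 is a small benzaldehyde and 12 a simple benzoic acid.

**Salicylaldehyde 8 to phenol 7.** The formyl C–C bond is cut. Phenol 7 has a single free ortho position, so magnesium-mediated ortho-formylation can only give 8. Electrophilic formylation of a fully etherified ring would not distinguish the two free ring positions.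

**Phenol 7 to 2,4,6-trihydroxybenzaldehyde 1, through 6, 5, 3 and 2.**
- The methyl ether of 6 is cut to phenol 5.
- The C–O bond of 5 is traced through formate 4 to the formyl group of 3 (Baeyer–Villiger), so the aldehyde carbon of 1 marks the site of the future 8-methoxy oxygen.
- The hydroxyl hydrogen-bonded to that aldehyde stays free in the bis-allylation (2) and is masked as a methoxymethyl ether (3). After unmasking it is the one free phenol of 7, which directs the formylation and later becomes O1.
- The forward steps are ordinary etherifications and one peracid oxidation that must prefer the aldehyde to the allyl alkenes.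

**Acid 12 to 4-hydroxybenzoic acid 9 and prenyl bromide 10.** The prenyl O–C bond is cut. Double alkylation to ester 11 and saponification avoid any need to distinguish the phenol from the acid.

## Roads not taken

**Alternative 1:** The cut is at C1'–C2 and C2–C3, with O1–C2 closing afterwards, so C2 comes from carbon monoxide.
- *Forward key step:* the enolate carbon of α-silyloxy ketone A1, carbon monoxide and aryl iodide A2 are joined by Pd(OAc)2 with 1,3-bis(diphenylphosphino)propane. The resulting diketone cyclises on the ortho phenol on acetic acid work-up to the silylated flavonol A3.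
- *Merits:* it is a three-component assembly. The C3 oxygen is present from the start, so no late C–H oxidation is needed. Fluoride removes all silyl groups without risk to the prenyl ether. In these respects it is better than the plan adopted here.
- *Weak points:* the nucleophile is an oxygen-substituted, hindered enolate next to a di-ortho-substituted aryl ketone, outside the usual methyl and methylene ketones of carbonylative α-arylation. The free ortho phenol of A1 sits beside aryl silyl ethers under basic conditions, which invites silyl migration. A1 needs the same regiodefined tetraoxygenated ring as 8 plus an oxygenated two-carbon chain, so it is no shorter to make.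
- *Comparison:* the chosen plan offers a ring closure of established type and a precursor reached by formylation and oxidation. It pays with a separate 3-hydroxylation.

**Alternative 2:** The cut is at C3–C4.
- *Forward key step:* a triazolium-derived N-heterocyclic carbene with Et3N cyclises dialdehyde A4 by intramolecular crossed benzoin reaction to the 3-hydroxychromanone A5 as a diastereomer mixture. A5 would then be dehydrogenated to 23.
- *Merits:* conditions are mild and metal-free, and the C3 oxygen arrives with the ring closure, so no amide base is needed. Here the alternative is at least as good. The diastereomer mixture is harmless because both stereocentres vanish on dehydrogenation.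
- *Weak points:* A4 contains an α-aryl-α-aryloxy acetaldehyde, which enolises and self-condenses easily and is awkward to make beside a second aldehyde. The carbene must add to the hindered, electron-rich, di-ortho-substituted aromatic aldehyde and leave the aliphatic one as acceptor; the reverse polarity gives the isomeric 4-hydroxychroman-3-one. The extra dehydrogenation is an oxidation in the presence of the prenyl alkene, and 3-hydroxyflavanones ring-open under base.
- *Comparison:* the chosen plan offers a stable precursor and a ring closure whose polarity cannot invert.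

**Alternative 3:** The cut is at C4a–C5, so ring A is built last on a pyranone derived from kojic acid A6.
- *Forward key step:* thermolysis of acyl Meldrum's acid A7 releases an acylketene whose enol is a dienylketene. It electrocyclises onto the pyranone carbon that becomes C4a and aromatises to A8, with free 5- and 7-hydroxyls.
- *Merits:* ring A needs no protecting groups. The 8- versus 6-methoxy question cannot arise, because the methoxy carbon is bonded to C8a from the outset. Only one protecting group remains to be removed. The end game is clearly better than in the chosen plan.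
- *Weak points:* the linear elaboration of A6 is long (arylation at the ring carbon beside oxygen, protection, conversion of the hydroxymethyl group into an α-methoxy acyl Meldrum's acid). The electrocyclisation must use a double bond of the vinylogous ester as triene terminus, and the acylketene can dimerise or be trapped instead. Removing the 3-O-protecting group needs Lewis acid or forcing fluoride.
- *Comparison:* the chosen plan offers cheap aromatic starting materials and a key step of known type, at the cost of two allyl groups and their removal.

Key step: step 11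

Remark on the chemistry: the target has no stereocentre, so no step sets or must preserve configuration. "Allyl" means prop-2-en-1-yl, "prenyl" means 3-methylbut-2-en-1-yl, and flavone means 2-phenyl-4H-chromen-4-one.

## Route

Step 1
Reactants: 1 2,4,6-trihydroxybenzaldehyde
Product: 2 2,4-bis(allyloxy)-6-hydroxybenzaldehyde
Conditions: allyl bromide (2.1 equiv), K2CO3 (2.2 equiv), acetone, 0 °C → rt
Reagents that add atoms: allyl bromide, C=CCBr
Why: Williamson ether synthesis; the para hydroxyl and one ortho hydroxyl are alkylated, while the remaining ortho hydroxyl is held in the hydrogen bond to the formyl oxygen and should react last, as is usual for phloroglucinol carbonyl compounds.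

Step 2
Reactants: 2 2,4-bis(allyloxy)-6-hydroxybenzaldehyde
Product: 3 2,4-bis(allyloxy)-6-(methoxymethoxy)benzaldehyde
Conditions: NaH (1.2 equiv), DMF, 0 °C; MOMCl (1.2 equiv), 0 °C → rt
Reagents that add atoms: chloromethyl methyl ether, COCCl
Why: O-alkylation of the phenoxide formed with NaH (Williamson type); deprotonation breaks the chelate, and the acetal masks the oxygen that later becomes O1.

Step 3
Reactants: 3 2,4-bis(allyloxy)-6-(methoxymethoxy)benzaldehyde
Product: 5 2,4-bis(allyloxy)-6-(methoxymethoxy)phenol, via aryl formate 4 (not isolated)
Conditions: mCPBA (1.2 equiv), CH2Cl2, 0 °C; then K2CO3 (cat.), MeOH, rt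
Reagents that add atoms: mCPBA, O=C(OO)c1cccc(Cl)c1
Why: Baeyer–Villiger oxidation; three ortho/para alkoxy groups make aryl migration fast, so the aldehyde should be consumed before the electron-poor terminal alkenes are epoxidised, and the formate is then removed by methanolysis.

Step 4
Reactants: 5 2,4-bis(allyloxy)-6-(methoxymethoxy)phenol
Product: 6 1,5-bis(allyloxy)-2-methoxy-3-(methoxymethoxy)benzene
Conditions: MeI (1.5 equiv), K2CO3, acetone, 50 °C
Reagents that add atoms: iodomethane, CI
Why: Williamson ether synthesis on the only free phenol; this fixes the future 8-methoxy group.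

Step 5
Reactants: 6 1,5-bis(allyloxy)-2-methoxy-3-(methoxymethoxy)benzene
Product: 7 3,5-bis(allyloxy)-2-methoxyphenol
Conditions: HCl (0.5 M) in MeOH, 40 °C
Reagents that add atoms: none
Why: acid-catalysed acetal exchange removes the methoxymethyl group; allyl and methyl aryl ethers are stable to dilute methanolic acid.

Step 6
Reactants: 7 3,5-bis(allyloxy)-2-methoxyphenol
Product: 8 4,6-bis(allyloxy)-2-hydroxy-3-methoxybenzaldehyde
Conditions: MgCl2 (1.5 equiv), Et3N (3.8 equiv), (CH2O)n, MeCN, 80 °C; aq. HCl work-up
Reagents that add atoms: paraformaldehyde (as formaldehyde), C=O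
Why: magnesium-mediated ortho-formylation; formaldehyde is delivered within the aryloxide–magnesium chelate formed from MgCl2 and Et3N to the single free ortho position, and the benzylic alkoxide is oxidised by hydride transfer to a second formaldehyde.

Step 7
Reactants: 9 4-hydroxybenzoic acid; 10 prenyl bromide (1-bromo-3-methylbut-2-ene)
Product: 12 4-(prenyloxy)benzoic acid, via prenyl 4-(prenyloxy)benzoate 11 (not isolated)
Conditions: 10 (2.3 equiv), K2CO3, DMF, rt; then NaOH, MeOH–H2O, 50 °C; cold dilute HCl to pH 4
Reagents that add atoms: none
Why: Williamson etherification with concurrent ester formation, then saponification of the prenyl ester; the aryl ether is inert to hydroxide and the brief cold acidification spares it.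

Step 8
Reactants: 8 4,6-bis(allyloxy)-2-hydroxy-3-methoxybenzaldehyde; 12 4-(prenyloxy)benzoic acid
Product: 13 3,5-bis(allyloxy)-2-formyl-6-methoxyphenyl 4-(prenyloxy)benzoate
Conditions: DCC (1.2 equiv), DMAP (0.2 equiv), CH2Cl2, 0 °C → rt
Reagents that add atoms: none
Why: Steglich esterification; the acylpyridinium intermediate acylates the only free phenol, the one beside OMe, and so forms the future O1–C2 bond under neutral conditions.

Step 9
Reactants: 13 3,5-bis(allyloxy)-2-formyl-6-methoxyphenyl 4-(prenyloxy)benzoate
Product: 14 4,6-bis(allyloxy)-3-methoxy-2-{[4-(prenyloxy)benzoyl]oxy}benzoic acid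
Conditions: NaClO2, NaH2PO4, 2-methyl-2-butene (30 equiv), t-BuOH–THF–H2O, 0 °C → rt
Reagents that add atoms: sodium chlorite, [Na+].[O-]Cl=O
Why: Pinnick oxidation; chlorous acid oxidises the aldehyde only, and the large excess of 2-methyl-2-butene traps hypochlorite before it can reach the prenyl alkene, the allyl groups or the ring.

Step 10
Reactants: 14 4,6-bis(allyloxy)-3-methoxy-2-{[4-(prenyloxy)benzoyl]oxy}benzoic acid
Product: 15 4,6-bis(allyloxy)-3-methoxy-2-{[4-(prenyloxy)benzoyl]oxy}benzoyl chloride
Conditions: 1-chloro-N,N,2-trimethylprop-1-en-1-amine (1.05 equiv), CH2Cl2, 0 °C → rt; volatiles removed, used crude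
Reagents that add atoms: 1-chloro-N,N,2-trimethylprop-1-en-1-amine, CC(C)=C(Cl)N(C)C
Why: acid chloride formation with an α-chloroenamine under neutral conditions; no HCl is released, so the prenyl alkene and ether are not exposed to acid.

Step 11
Reactants: 15 4,6-bis(allyloxy)-3-methoxy-2-{[4-(prenyloxy)benzoyl]oxy}benzoyl chloride; 16 methyltriphenylphosphonium bromide
Product: 20 5,7-bis(allyloxy)-8-methoxy-4'-prenyloxyflavone, via methylenetriphenylphosphorane 17 (not isolated), via acylmethylphosphonium chloride 18 (not isolated), via acylphosphorane 19 (not isolated)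
Conditions: 16 (2.2 equiv), NaN(SiMe3)2 (2.1 equiv), THF, 0 °C; 15 in THF added at −78 °C, then rt; PhMe, 110 °C
Reagents that add atoms: none
Why: Acid chloride 15 C-acylates the non-stabilised ylide 17 (from 16 and NaN(SiMe3)2) to phosphonium chloride 18, forming C3–C4, and a second equivalent of 17 at once removes the acidified α-proton to leave the stabilised acylphosphorane 19. On heating, the ylide carbon of 19 adds to the carbonyl of the neighbouring aryl ester and the oxaphosphetane collapses with loss of Ph3P=O to give the C2=C3 bond (intramolecular Wittig olefination of an ester). Ring C closes in a 6-exo-trig mode, the ylide carbon attacking the ester C=O so that C3, C4, C4a, C8a, O1 and C2 form the pyranone. The closest known reaction type is the acylation of phosphorus ylides by O-acylsalicylic acid derivatives with closure of the acylphosphorane onto the ester carbonyl, an established entry to chromones and flavones. No stereocentre is formed. The step needs the ylide to attack the acid chloride and not the aryl ester; the much higher electrophilicity of the acid chloride at −78 °C, and addition of 15 to exactly two equivalents of 17 so that proton transfer consumes free ylide as fast as 18 appears, secure this. Regiochemistry needs no control here, because the aroyl group sits on the only non-allylated oxygen ortho to the acyl group, the one beside OMe, so only the 8-methoxy flavone can form.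

Step 12
Reactants: 20 5,7-bis(allyloxy)-8-methoxy-4'-prenyloxyflavone
Product: 23 5,7-bis(allyloxy)-3-hydroxy-8-methoxy-4'-prenyloxyflavone, via 3-lithioflavone 21 (not isolated), via lithium aryltrimethoxyborate 22 (not isolated)
Conditions: LiN(i-Pr)2 (1.3 equiv), THF, −78 °C; B(OMe)3 (2 equiv), −78 → 0 °C; AcOH, 30% H2O2, 0 °C → rt
Reagents that add atoms: hydrogen peroxide, OO
Why: directed lithiation–borylation–oxidation; the carbonyl-flanked C3–H of a flavone is removed by the amide base at −78 °C, the vinyl-lithium is trapped on boron, and peroxide-induced 1,2-migration turns C–B into C–O with only brief cold exposure of the prenyl alkene to the oxidant.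

Step 13
Reactants: 23 5,7-bis(allyloxy)-3-hydroxy-8-methoxy-4'-prenyloxyflavone
Product: 24 3,5,7-trihydroxy-8-methoxy-4'-prenyloxyflavone (target)
Conditions: Pd(PPh3)4 (5 mol %), morpholine (10 equiv), degassed THF, rt
Reagents that add atoms: none
Why: Tsuji–Trost deallylation; zerovalent palladium ionises the two unsubstituted allyl aryl ethers, whose aryloxides are good leaving groups, and morpholine captures the π-allyl complex, while the hindered trisubstituted prenyl ether should react far more slowly.

## Compound list

1 | 2,4,6-trihydroxybenzaldehyde | O=Cc1c(O)cc(O)cc1O | starting material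
2 | 2,4-bis(allyloxy)-6-hydroxybenzaldehyde | O=Cc1c(O)cc(OCC=C)cc1OCC=C | intermediate
3 | 2,4-bis(allyloxy)-6-(methoxymethoxy)benzaldehyde | O=Cc1c(OCOC)cc(OCC=C)cc1OCC=C | intermediate
4 | 2,4-bis(allyloxy)-6-(methoxymethoxy)phenyl formate | O=COc1c(OCOC)cc(OCC=C)cc1OCC=C | intermediate
5 | 2,4-bis(allyloxy)-6-(methoxymethoxy)phenol | Oc1c(OCOC)cc(OCC=C)cc1OCC=C | intermediate
6 | 1,5-bis(allyloxy)-2-methoxy-3-(methoxymethoxy)benzene | COc1c(OCOC)cc(OCC=C)cc1OCC=C | intermediate
7 | 3,5-bis(allyloxy)-2-methoxyphenol | COc1c(O)cc(OCC=C)cc1OCC=C | intermediate
8 | 4,6-bis(allyloxy)-2-hydroxy-3-methoxybenzaldehyde | O=Cc1c(O)c(OC)c(OCC=C)cc1OCC=C | intermediate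
9 | 4-hydroxybenzoic acid | O=C(O)c1ccc(O)cc1 | starting material
10 | prenyl bromide (1-bromo-3-methylbut-2-ene) | CC(C)=CCBr | starting material
11 | prenyl 4-(prenyloxy)benzoate | CC(C)=CCOC(=O)c1ccc(OCC=C(C)C)cc1 | intermediate
12 | 4-(prenyloxy)benzoic acid | OC(=O)c1ccc(OCC=C(C)C)cc1 | intermediate
13 | 3,5-bis(allyloxy)-2-formyl-6-methoxyphenyl 4-(prenyloxy)benzoate | O=Cc1c(OC(=O)c2ccc(OCC=C(C)C)cc2)c(OC)c(OCC=C)cc1OCC=C | intermediate
14 | 4,6-bis(allyloxy)-3-methoxy-2-{[4-(prenyloxy)benzoyl]oxy}benzoic acid | OC(=O)c1c(OC(=O)c2ccc(OCC=C(C)C)cc2)c(OC)c(OCC=C)cc1OCC=C | intermediate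
15 | 4,6-bis(allyloxy)-3-methoxy-2-{[4-(prenyloxy)benzoyl]oxy}benzoyl chloride | ClC(=O)c1c(OC(=O)c2ccc(OCC=C(C)C)cc2)c(OC)c(OCC=C)cc1OCC=C | intermediate
16 | methyltriphenylphosphonium bromide | C[P+](c1ccccc1)(c1ccccc1)c1ccccc1.[Br-] | starting material
17 | methylenetriphenylphosphorane | C=P(c1ccccc1)(c1ccccc1)c1ccccc1 | intermediate
18 | {2-[4,6-bis(allyloxy)-3-methoxy-2-{[4-(prenyloxy)benzoyl]oxy}phenyl]-2-oxoethyl}triphenylphosphonium chloride | O=C(C[P+](c1ccccc1)(c1ccccc1)c1ccccc1)c1c(OC(=O)c2ccc(OCC=C(C)C)cc2)c(OC)c(OCC=C)cc1OCC=C.[Cl-] | intermediate
19 | 3,5-bis(allyloxy)-6-methoxy-2-[(triphenyl-λ5-phosphanylidene)acetyl]phenyl 4-(prenyloxy)benzoate | O=C(C=P(c1ccccc1)(c1ccccc1)c1ccccc1)c1c(OC(=O)c2ccc(OCC=C(C)C)cc2)c(OC)c(OCC=C)cc1OCC=C | intermediate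
20 | 5,7-bis(allyloxy)-8-methoxy-4'-prenyloxyflavone | C=CCOc1cc(OCC=C)c2c(=O)cc(-c3ccc(OCC=C(C)C)cc3)oc2c1OC | intermediate
21 | 5,7-bis(allyloxy)-3-lithio-8-methoxy-4'-prenyloxyflavone | [Li]c1c(-c2ccc(OCC=C(C)C)cc2)oc2c(OC)c(OCC=C)cc(OCC=C)c2c1=O | intermediate
22 | lithium [5,7-bis(allyloxy)-8-methoxy-4-oxo-2-(4-prenyloxyphenyl)-4H-chromen-3-yl]trimethoxyborate | [Li+].CO[B-](OC)(OC)c1c(-c2ccc(OCC=C(C)C)cc2)oc2c(OC)c(OCC=C)cc(OCC=C)c2c1=O | intermediate
23 | 5,7-bis(allyloxy)-3-hydroxy-8-methoxy-4'-prenyloxyflavone | C=CCOc1cc(OCC=C)c2c(=O)c(O)c(-c3ccc(OCC=C(C)C)cc3)oc2c1OC | intermediate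
24 | 3,5,7-trihydroxy-8-methoxy-4'-prenyloxyflavone | COc1c(O)cc(O)c2c(=O)c(O)c(-c3ccc(OCC=C(C)C)cc3)oc12 | target

## Step count and uncertain steps

Total: 13 steps. Longest linear sequence: 12 steps (steps 1–6 and 8–13, from 2,4,6-trihydroxybenzaldehyde 1); step 7 is the one-step side branch.

**Step 11 (key step).** After the ylide carbon of 19 has added to the ester carbonyl, the intermediate may expel the ring A aryloxide instead of Ph3P=O (an O-to-C aroyl transfer), and the twisted, di-ortho-substituted acyl group may slow the closure. Attack of free ylide on the aryl ester during the acylation is the second possibility. The fallback uses the aroyl transfer deliberately. It sets out from 15, where Me2CuLi in THF at −78 °C replaces chloride by methyl to give 2-acetyl-3,5-bis(allyloxy)-6-methoxyphenyl 4-(prenyloxy)benzoate F1. LiN(SiMe3)2 in THF then brings about the Baker–Venkataraman rearrangement to 1-[4,6-bis(allyloxy)-2-hydroxy-3-methoxyphenyl]-3-[4-(prenyloxy)phenyl]propane-1,3-dione F2. Cyclodehydration in AcOH buffered with NaOAc at 90 °C closes O1–C2 through the one free phenol, and the sequence returns to the route at 20.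

**Step 12.** The amide base may deprotonate the allylic O–CH2 groups of the three ethers or add at C2 in competition with C3 metalation, and the peroxide may attack the prenyl alkene during a sluggish boron oxidation. The fallback builds the 3-oxygen by the Algar–Flynn–Oyamada reaction and sets out from 8. MeMgBr (2.5 equiv, THF, 0 °C) gives 3,5-bis(allyloxy)-2-(1-hydroxyethyl)-6-methoxyphenol F3 (racemic), and MnO2 in CH2Cl2 oxidises it to 1-[4,6-bis(allyloxy)-2-hydroxy-3-methoxyphenyl]ethan-1-one F4. Claisen–Schmidt condensation (KOH, EtOH) with 4-(prenyloxy)benzaldehyde F5, made from 4-hydroxybenzaldehyde and 10 with K2CO3, gives (E)-1-[4,6-bis(allyloxy)-2-hydroxy-3-methoxyphenyl]-3-[4-(prenyloxy)phenyl]prop-2-en-1-one F6. Cold alkaline H2O2 (NaOH, MeOH, 0 °C) then cyclises and oxidises F6, and the sequence returns at 23. The known price is the tendency of chalcones with an alkoxy group ortho to the carbonyl to divert to aurones.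

**Step 13.** Once the allyl groups are gone, zerovalent palladium may slowly ionise the prenyl ether as well, and the π-allyl complex may C-allylate the liberated, electron-rich ring A if the scavenger is too slow. The fallback changes the mechanism of deprotection and sets out from 23. [Ir(cod)(PMePh2)2]PF6, activated with H2 in THF, isomerises only the monosubstituted allyl ethers, giving 3-hydroxy-8-methoxy-4'-prenyloxy-5,7-bis[(E)-prop-1-en-1-yloxy]flavone F7. The enol ethers are then hydrolysed with HgCl2 and HgO in aqueous acetone, which returns the route to 24.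

**Step 3.** The peracid may epoxidise an allyl ether in competition with the Baeyer–Villiger oxidation, and the very electron-rich phenol 5 may be oxidised further during formate cleavage. The fallback avoids peracid and sets out from 2. A Dakin oxidation (30% H2O2, aq. NaOH, THF, 0 °C), which needs the free ortho hydroxyl, gives 3,5-bis(allyloxy)benzene-1,2-diol F8. MOMCl (1.0 equiv) with i-Pr2NEt in CH2Cl2 at −20 °C should then etherify the less hindered and more acidic hydroxyl (meta to both allyloxy groups), and the sequence returns at 5. The weak point of this fallback is the regioselectivity of that mono-protection.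

**Step 1.** The phloroglucinol-type phenoxide may be allylated on carbon, and some alkylation may occur at the chelated hydroxyl. The fallback replaces phenoxide alkylation by a Mitsunobu reaction and sets out from 1. Allyl alcohol (2.1 equiv), PPh3 and diisopropyl azodicarboxylate in THF at 0 °C etherify the two non-chelated hydroxyls without a free phenoxide and return to the route at 2. It forms no new compound (F0).

## Further compounds

F1 | step 11 | 2-acetyl-3,5-bis(allyloxy)-6-methoxyphenyl 4-(prenyloxy)benzoate | CC(=O)c1c(OC(=O)c2ccc(OCC=C(C)C)cc2)c(OC)c(OCC=C)cc1OCC=C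
F2 | step 11 | 1-[4,6-bis(allyloxy)-2-hydroxy-3-methoxyphenyl]-3-[4-(prenyloxy)phenyl]propane-1,3-dione | O=C(CC(=O)c1ccc(OCC=C(C)C)cc1)c1c(O)c(OC)c(OCC=C)cc1OCC=C
F3 | step 12 | 3,5-bis(allyloxy)-2-(1-hydroxyethyl)-6-methoxyphenol (racemic) | CC(O)c1c(O)c(OC)c(OCC=C)cc1OCC=C
F4 | step 12 | 1-[4,6-bis(allyloxy)-2-hydroxy-3-methoxyphenyl]ethan-1-one | CC(=O)c1c(O)c(OC)c(OCC=C)cc1OCC=C
F5 | step 12 | 4-(prenyloxy)benzaldehyde | CC(C)=CCOc1ccc(C=O)cc1
F6 | step 12 | (E)-1-[4,6-bis(allyloxy)-2-hydroxy-3-methoxyphenyl]-3-[4-(prenyloxy)phenyl]prop-2-en-1-one | O=C(/C=C/c1ccc(OCC=C(C)C)cc1)c1c(O)c(OC)c(OCC=C)cc1OCC=C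
F7 | step 13 | 3-hydroxy-8-methoxy-4'-prenyloxy-5,7-bis[(E)-prop-1-en-1-yloxy]flavone | C/C=C/Oc1cc(O/C=C/C)c2c(=O)c(O)c(-c3ccc(OCC=C(C)C)cc3)oc2c1OC
F8 | step 3 | 3,5-bis(allyloxy)benzene-1,2-diol | Oc1cc(OCC=C)cc(OCC=C)c1O
F0 | step 1 | none | none
A1 | alternative 1 | 2-(tert-butyldimethylsilyloxy)-1-[2-hydroxy-3-methoxy-4,6-bis(triisopropylsilyloxy)phenyl]ethan-1-one | COc1c(O)c(C(=O)CO[Si](C)(C)C(C)(C)C)c(O[Si](C(C)C)(C(C)C)C(C)C)cc1O[Si](C(C)C)(C(C)C)C(C)C
A2 | alternative 1 | 1-iodo-4-(prenyloxy)benzene | CC(C)=CCOc1ccc(I)cc1
A3 | alternative 1 | 3-(tert-butyldimethylsilyloxy)-8-methoxy-4'-prenyloxy-5,7-bis(triisopropylsilyloxy)flavone | COc1c(O[Si](C(C)C)(C(C)C)C(C)C)cc(O[Si](C(C)C)(C(C)C)C(C)C)c2c(=O)c(O[Si](C)(C)C(C)(C)C)c(-c3ccc(OCC=C(C)C)cc3)oc12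
A4 | alternative 2 | 4,6-bis(allyloxy)-3-methoxy-2-{2-oxo-1-[4-(prenyloxy)phenyl]ethoxy}benzaldehyde (racemic) | O=Cc1c(OC(C=O)c2ccc(OCC=C(C)C)cc2)c(OC)c(OCC=C)cc1OCC=C
A5 | alternative 2 | 5,7-bis(allyloxy)-3-hydroxy-8-methoxy-2-[4-(prenyloxy)phenyl]chroman-4-one (mixture of diastereomers) | C=CCOc1cc(OCC=C)c2c(c1OC)OC(c1ccc(OCC=C(C)C)cc1)C(O)C2=O
A6 | alternative 3 | kojic acid (5-hydroxy-2-(hydroxymethyl)-4H-pyran-4-one) | O=c1cc(CO)occ1O
A7 | alternative 3 | 5-{2-methoxy-2-[4-oxo-6-(4-prenyloxyphenyl)-5-(2-trimethylsilylethoxymethoxy)-4H-pyran-2-yl]acetyl}-2,2-dimethyl-1,3-dioxane-4,6-dione (racemic) | COC(C(=O)C1C(=O)OC(C)(C)OC1=O)c1cc(=O)c(OCOCC[Si](C)(C)C)c(-c2ccc(OCC=C(C)C)cc2)o1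
A8 | alternative 3 | 5,7-dihydroxy-8-methoxy-4'-prenyloxy-3-(2-trimethylsilylethoxymethoxy)flavone | COc1c(O)cc(O)c2c(=O)c(OCOCC[Si](C)(C)C)c(-c3ccc(OCC=C(C)C)cc3)oc12
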